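**Retrosynthetic overview**

1. Target 23 ⇐ acetylation and desilylation of 21; the 2‑bromo‑enone ⇐ bromide opening and dehydration of a 10,11‑epoxy‑9‑ketone, made from 17 by hydroxyl‑directed epoxidation and oxidation of the ring carbinol (1,3‑carbonyl transposition).
2. C12 carbinol and ω‑chain ⇐ 1,2‑addition of an oct‑2‑ynyl zinc reagent to the ketone of hydroxycyclopentenone 13, anti to the C8 side chain, then Lindlar reduction.
3. Cyclopentenone 13 (the only carbocycle) ⇐ Piancatelli rearrangement of furylcarbinol 11: conrotatory 4π electrocyclization forming C8–C9, with C8 controlled by C7.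
4. 11 ⇐ 2‑furyllithium + α‑silyloxy aldehyde 8; C7 and the 5Z alkene ⇐ (R)‑glyceraldehyde acetonide (from D‑mannitol) by Z‑selective Wittig.
5. Ring order: the bought dioxolane is opened (step 2), the cyclopentenone is formed (step 6), and a transient epoxide (steps 9–11) delivers the bromine.

Assumption: prostanoid atom numbers are used in the explanations (C1 ester carbon, C7 acetoxy carbon, C8–C12 ring, C13–C20 octenyl chain); 1, 2, 9 and 14 are bought.

**Route**

Step 1
Reactants: 1 (R)-2,2-dimethyl-1,3-dioxolane-4-carbaldehyde; 2 (5-methoxy-5-oxopentyl)triphenylphosphonium bromide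
Product: 4 methyl (5Z)-6-[(4S)-2,2-dimethyl-1,3-dioxolan-4-yl]hex-5-enoate, via phosphorus ylide 3 (not isolated)
Conditions: 2, NaHMDS, THF, −78 °C; then 1, −78 °C → rt
Reagents that add atoms: none
Why: Salt‑free Wittig olefination with a non‑stabilised ylide gives the (Z)‑alkene through the kinetic cis‑oxaphosphetane, and the bought stereocentre (future C7) is not enolised at −78 °C.

Step 2
Reactants: 4
Product: 5 methyl (5Z,7S)-7,8-dihydroxyoct-5-enoate
Conditions: AcOH/H2O (4:1), 40 °C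
Reagents that add atoms: none
Why: Acid‑catalysed acetal hydrolysis frees the 1,2‑diol without touching the methyl ester, the alkene or C7.

Step 3
Reactants: 5
Product: 7 methyl (5Z,7S)-7-[(tert-butyldimethylsilyl)oxy]-8-[(triethylsilyl)oxy]oct-5-enoate, via mono-TES ether 6 (not isolated)
Conditions: TESCl (1.05 equiv), imidazole, CH2Cl2, −78 → −20 °C; then TBSOTf, 2,6-lutidine, −78 → 0 °C
Reagents that add atoms: chlorotriethylsilane, CC[Si](Cl)(CC)CC; tert-butyldimethylsilyl trifluoromethanesulfonate, CC(C)(C)[Si](C)(C)OS(=O)(=O)C(F)(F)F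
Why: Silyl ether formation is differentiated by sterics, the primary hydroxyl taking the TES group at low temperature and the hindered allylic secondary hydroxyl then being capped by the more reactive TBS triflate.

Step 4
Reactants: 7
Product: 8 methyl (5Z,7S)-7-[(tert-butyldimethylsilyl)oxy]-8-oxooct-5-enoate
Conditions: (COCl)2, DMSO, CH2Cl2, −78 → −30 °C; then Et3N, −78 → 0 °C; used crude
Reagents that add atoms: none
Why: Under Swern conditions activated DMSO cleaves the unhindered primary TES ether oxidatively to the aldehyde while the secondary TBS ether is inert, and the cold amine work‑up avoids epimerisation or conjugation of the α‑silyloxy aldehyde.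

Step 5
Reactants: 8; 9 furan
Product: 11 methyl (5Z,7S)-7-[(tert-butyldimethylsilyl)oxy]-8-(furan-2-yl)-8-hydroxyoct-5-enoate (C8 epimers), via 2-furyllithium 10 (not isolated)
Conditions: 9, n-BuLi, THF, 0 °C; then 8 (1.0 equiv), −78 °C; aq. NH4Cl
Reagents that add atoms: none
Why: 1,2‑Addition of the aryllithium to the aldehyde is much faster than attack on the methyl ester at −78 °C, and the new carbinol centre (C8) need not be controlled because it is ionised in the next step.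

Step 6
Reactants: 11
Product: 13 methyl (5Z,7S)-7-[(tert-butyldimethylsilyl)oxy]-7-[(1R,5R)-5-hydroxy-2-oxocyclopent-3-en-1-yl]hept-5-enoate, via hydroxydienal 12 (not isolated)
Conditions: ZnCl2 (2 equiv), 1,4-dioxane/H2O (3:1), pH 5–6, 85 °C
Reagents that add atoms: water, O
Why: Piancatelli rearrangement: ionisation of the furfuryl alcohol, water addition at furan C5 and ring opening give 12, whose O‑protonated form (a 1,4‑dihydroxypentadienyl cation) closes by thermal conrotatory 4π electrocyclization, placing the ring hydroxyl trans to the side chain, while C8 is set by C7 because allylic 1,3‑strain holds C7–H in the dienol plane and the new σ‑bond forms on the face away from the alkenyl carbon C6 (silyloxy group outside).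

Step 7
Reactants: 13; 14 1-bromooct-2-yne
Product: 16 methyl (5Z,7S)-7-[(tert-butyldimethylsilyl)oxy]-7-[(1R,2R,5R)-2,5-dihydroxy-2-(oct-2-yn-1-yl)cyclopent-3-en-1-yl]hept-5-enoate, via allenylzinc bromide 15 (not isolated)
Conditions: 14 (3.5 equiv), activated Zn dust, THF, 0 °C; then 13, −40 → 0 °C; aq. NH4Cl
Reagents that add atoms: none
Why: Barbier‑type propargylation in which the allenylzinc adds 1,2 to the ketone through a cyclic SE2′ transition state to give the homopropargylic tertiary alcohol, attacking anti to the bulky C8 substituent (the face also carrying the zinc alkoxide of the ring hydroxyl), which sets C12 with its hydroxyl cis to the side chain; the ester is inert to the zinc reagent.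

Step 8
Reactants: 16
Product: 17 methyl (5Z,7S)-7-[(tert-butyldimethylsilyl)oxy]-7-{(1R,2R,5R)-2,5-dihydroxy-2-[(2Z)-oct-2-en-1-yl]cyclopent-3-en-1-yl}hept-5-enoate
Conditions: H2 (1 atm), Lindlar catalyst, quinoline, EtOAc, rt
Reagents that add atoms: none
Why: Lindlar semi‑hydrogenation adds H2 syn to the alkyne on poisoned palladium and stops at the (Z)‑alkene, leaving the existing alkenes untouched.

Step 9
Reactants: 17
Product: 18 methyl (5Z,7S)-7-[(tert-butyldimethylsilyl)oxy]-7-{(2S,3R,4S)-2,4-dihydroxy-2-[(2Z)-oct-2-en-1-yl]-6-oxabicyclo[3.1.0]hexan-3-yl}hept-5-enoate (epoxide on either face)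
Conditions: VO(acac)2 (5 mol %), t-BuOOH (1.2 equiv), CH2Cl2, 0 °C
Reagents that add atoms: tert-butyl hydroperoxide, CC(C)(C)OO
Why: Vanadium‑catalysed hydroxyl‑directed epoxidation is fastest at the ring alkene, the only one allylic to both hydroxyls, so the two chain (Z)‑alkenes survive, and the epoxide configuration is irrelevant because both epoxide centres are erased in step 11.

Step 10
Reactants: 18
Product: 19 methyl (5Z,7S)-7-[(tert-butyldimethylsilyl)oxy]-7-{(2S,3R)-2-hydroxy-2-[(2Z)-oct-2-en-1-yl]-4-oxo-6-oxabicyclo[3.1.0]hexan-3-yl}hept-5-enoate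
Conditions: Dess–Martin periodinane, NaHCO3, CH2Cl2, 0 °C → rt
Reagents that add atoms: none
Why: Dess–Martin oxidation converts the secondary ring carbinol into the C9 ketone under buffered, non‑epimerising conditions, with the tertiary alcohol, epoxide, silyl ether and alkenes inert.

Step 11
Reactants: 19
Product: 21 methyl (5Z,7S)-7-{(1R,2S)-4-bromo-2-hydroxy-2-[(2Z)-oct-2-en-1-yl]-5-oxocyclopent-3-en-1-yl}-7-[(tert-butyldimethylsilyl)oxy]hept-5-enoate, via bromohydrin 20 (not isolated)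
Conditions: 48% aq. HBr (2 equiv), THF, 0 °C → rt
Reagents that add atoms: hydrogen bromide, Br
Why: Acid‑mediated opening of the α,β‑epoxy ketone by bromide at the α‑carbon (SN2 next to the carbonyl, the β‑carbon being neopentylic) and dehydration of the resulting β‑hydroxy ketone through its enol give the 2‑bromo‑enone without any electrophilic bromine that would add to the chain alkenes.

Step 12
Reactants: 21
Product: 22 methyl (5Z,7S)-7-{(1R,2S)-4-bromo-2-hydroxy-2-[(2Z)-oct-2-en-1-yl]-5-oxocyclopent-3-en-1-yl}-7-hydroxyhept-5-enoate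
Conditions: HF·pyridine, pyridine, THF, 0 °C → rt
Reagents that add atoms: none
Why: Buffered fluoride desilylation frees the C7 hydroxyl without the basic conditions that would cause β‑elimination to the cross‑conjugated dienone.

Step 13
Reactants: 22
Product: 23 7-acetoxy-7,8-dihydrobromovulone I
Conditions: Ac2O, pyridine, DMAP (cat.), CH2Cl2, 0 °C
Reagents that add atoms: acetic anhydride, CC(=O)OC(C)=O
Why: DMAP‑catalysed acylation takes the secondary allylic C7 hydroxyl only, because the tertiary C12 hydroxyl is too hindered to react at 0 °C.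

**Compound list**

1 | (R)-2,2-dimethyl-1,3-dioxolane-4-carbaldehyde ((R)-glyceraldehyde acetonide) | O=C[C@H]1COC(C)(C)O1 | starting material
2 | (5-methoxy-5-oxopentyl)triphenylphosphonium bromide | COC(=O)CCCC[P+](c1ccccc1)(c1ccccc1)c1ccccc1.[Br-] | starting material
3 | methyl 5-(triphenyl-λ5-phosphanylidene)pentanoate (ylide) | COC(=O)CCCC=P(c1ccccc1)(c1ccccc1)c1ccccc1 | intermediate
4 | methyl (5Z)-6-[(4S)-2,2-dimethyl-1,3-dioxolan-4-yl]hex-5-enoate | COC(=O)CCC/C=C\[C@H]1COC(C)(C)O1 | intermediate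
5 | methyl (5Z,7S)-7,8-dihydroxyoct-5-enoate | COC(=O)CCC/C=C\[C@H](O)CO | intermediate
6 | methyl (5Z,7S)-7-hydroxy-8-[(triethylsilyl)oxy]oct-5-enoate | COC(=O)CCC/C=C\[C@H](O)CO[Si](CC)(CC)CC | intermediate
7 | methyl (5Z,7S)-7-[(tert-butyldimethylsilyl)oxy]-8-[(triethylsilyl)oxy]oct-5-enoate | COC(=O)CCC/C=C\[C@H](O[Si](C)(C)C(C)(C)C)CO[Si](CC)(CC)CC | intermediate
8 | methyl (5Z,7S)-7-[(tert-butyldimethylsilyl)oxy]-8-oxooct-5-enoate | COC(=O)CCC/C=C\[C@H](O[Si](C)(C)C(C)(C)C)C=O | intermediate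
9 | furan | c1ccoc1 | starting material
10 | 2-furyllithium | [Li]c1ccco1 | intermediate
11 | methyl (5Z,7S)-7-[(tert-butyldimethylsilyl)oxy]-8-(furan-2-yl)-8-hydroxyoct-5-enoate (C8 epimers) | COC(=O)CCC/C=C\[C@H](O[Si](C)(C)C(C)(C)C)C(O)c1ccco1 | intermediate
12 | methyl (5Z,7S,8Z,10Z)-7-[(tert-butyldimethylsilyl)oxy]-9-hydroxy-12-oxododeca-5,8,10-trienoate | O=C/C=C\C(O)=C\[C@@H](O[Si](C)(C)C(C)(C)C)/C=C\CCCC(=O)OC | intermediate
13 | methyl (5Z,7S)-7-[(tert-butyldimethylsilyl)oxy]-7-[(1R,5R)-5-hydroxy-2-oxocyclopent-3-en-1-yl]hept-5-enoate | COC(=O)CCC/C=C\[C@H](O[Si](C)(C)C(C)(C)C)[C@@H]1C(=O)C=C[C@H]1O | intermediate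
14 | 1-bromooct-2-yne | CCCCCC#CCBr | starting material
15 | bromo(octa-1,2-dien-3-yl)zinc | CCCCCC(=C=C)[Zn]Br | intermediate
16 | methyl (5Z,7S)-7-[(tert-butyldimethylsilyl)oxy]-7-[(1R,2R,5R)-2,5-dihydroxy-2-(oct-2-yn-1-yl)cyclopent-3-en-1-yl]hept-5-enoate | COC(=O)CCC/C=C\[C@H](O[Si](C)(C)C(C)(C)C)[C@@H]1[C@@](O)(CC#CCCCCC)C=C[C@H]1O | intermediate
17 | methyl (5Z,7S)-7-[(tert-butyldimethylsilyl)oxy]-7-{(1R,2R,5R)-2,5-dihydroxy-2-[(2Z)-oct-2-en-1-yl]cyclopent-3-en-1-yl}hept-5-enoate | COC(=O)CCC/C=C\[C@H](O[Si](C)(C)C(C)(C)C)[C@@H]1[C@@](O)(C/C=C\CCCCC)C=C[C@H]1O | intermediate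
18 | methyl (5Z,7S)-7-[(tert-butyldimethylsilyl)oxy]-7-{(2S,3R,4S)-2,4-dihydroxy-2-[(2Z)-oct-2-en-1-yl]-6-oxabicyclo[3.1.0]hexan-3-yl}hept-5-enoate (epoxide carbons unassigned) | COC(=O)CCC/C=C\[C@H](O[Si](C)(C)C(C)(C)C)[C@@H]1[C@@](O)(C/C=C\CCCCC)C2OC2[C@H]1O | intermediate
19 | methyl (5Z,7S)-7-[(tert-butyldimethylsilyl)oxy]-7-{(2S,3R)-2-hydroxy-2-[(2Z)-oct-2-en-1-yl]-4-oxo-6-oxabicyclo[3.1.0]hexan-3-yl}hept-5-enoate (epoxide carbons unassigned) | COC(=O)CCC/C=C\[C@H](O[Si](C)(C)C(C)(C)C)[C@@H]1[C@@](O)(C/C=C\CCCCC)C2OC2C1=O | intermediate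
20 | methyl (5Z,7S)-7-{(1R,2S)-4-bromo-2,3-dihydroxy-2-[(2Z)-oct-2-en-1-yl]-5-oxocyclopentyl}-7-[(tert-butyldimethylsilyl)oxy]hept-5-enoate (ring C3 and C4 unassigned) | COC(=O)CCC/C=C\[C@H](O[Si](C)(C)C(C)(C)C)[C@@H]1[C@@](O)(C/C=C\CCCCC)C(O)C(Br)C1=O | intermediate
21 | methyl (5Z,7S)-7-{(1R,2S)-4-bromo-2-hydroxy-2-[(2Z)-oct-2-en-1-yl]-5-oxocyclopent-3-en-1-yl}-7-[(tert-butyldimethylsilyl)oxy]hept-5-enoate | COC(=O)CCC/C=C\[C@H](O[Si](C)(C)C(C)(C)C)[C@@H]1[C@@](O)(C/C=C\CCCCC)C=C(Br)C1=O | intermediate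
22 | methyl (5Z,7S)-7-{(1R,2S)-4-bromo-2-hydroxy-2-[(2Z)-oct-2-en-1-yl]-5-oxocyclopent-3-en-1-yl}-7-hydroxyhept-5-enoate | COC(=O)CCC/C=C\[C@H](O)[C@@H]1[C@@](O)(C/C=C\CCCCC)C=C(Br)C1=O | intermediate
23 | 7-acetoxy-7,8-dihydrobromovulone I; methyl (5Z,7S)-7-acetoxy-7-{(1R,2S)-4-bromo-2-hydroxy-2-[(2Z)-oct-2-en-1-yl]-5-oxocyclopent-3-en-1-yl}hept-5-enoate | CCCCC/C=C\C[C@@]1(O)C=C(Br)C(=O)[C@@H]1[C@H](/C=C\CCCC(=O)OC)OC(C)=O | target

**Step count and risks**

Total step count: 13. Longest linear sequence: 13 steps (from 1; 2, 9 and 14 are bought).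

Steps most likely to fail:

Step 6 (electrocyclization). The silyloxy group next to the carbinol slows ionisation of 11, so elimination or TBS loss can compete, and the 1,2‑induction from C7 may be modest. The fallback sets out from 11 and comes back at 13. Ionic hydrogenation (Et3SiH, TFA, CH2Cl2, −20 °C) removes the carbinol oxygen and gives methyl (5Z,7R)-7-[(tert-butyldimethylsilyl)oxy]-8-(furan-2-yl)oct-5-enoate F1 (7R only because the CIP ranks change). Photo‑oxygenation (O2, hν, tetraphenylporphyrin, CH2Cl2, −78 °C), a [4+2] cycloaddition of singlet oxygen to the furan, gives the endoperoxide methyl (5Z,7R)-7-[(tert-butyldimethylsilyl)oxy]-8-(2,3,7-trioxabicyclo[2.2.1]hept-5-en-1-yl)oct-5-enoate F2. Me2S in the same flask reduces it to the (Z)-4-oxo-enal methyl (5Z,7R,10Z)-7-[(tert-butyldimethylsilyl)oxy]-9,12-dioxododeca-5,10-dienoate F3. Warming F3 in dioxane/pH 6 phosphate buffer enolises it to 12, which closes to 13 as before. This reaches the pentadienyl system without a cation next to the silyloxy carbon, but it does not improve the induction from C7.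

Step 7 (zinc addition). The propargyl/allenyl zinc pair can leak to the allenyl carbinol, and the facial preference rests on the C8 substituent alone. The fallback sets out from 13 and comes back at 17. Allylzinc bromide F4 (allyl bromide, Zn, THF, 0 °C), which has no regiochemical ambiguity, adds to the ketone to give methyl (5Z,7S)-7-[(tert-butyldimethylsilyl)oxy]-7-[(1R,2R,5R)-2,5-dihydroxy-2-(prop-2-en-1-yl)cyclopent-3-en-1-yl]hept-5-enoate F5. Z‑selective cross‑metathesis of its terminal alkene with hept‑1‑ene (cyclometalated Ru Z‑selective catalyst, THF, 35 °C) then gives 17 directly, so the Lindlar step is not needed.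

Step 11 (epoxide to bromo‑enone). Aqueous HBr may cleave the TBS ether early, or the bromohydrin may resist dehydration next to the tertiary carbinol. The fallback sets out from 8 and comes back at 21; it brings the bromine in with the furan. 2,4‑Dibromofuran undergoes Br/Li exchange at the α‑bromine (n‑BuLi, Et2O, −78 °C) to 4-bromo-2-furyllithium F6, which adds to 8 to give methyl (5Z,7S)-8-(4-bromofuran-2-yl)-7-[(tert-butyldimethylsilyl)oxy]-8-hydroxyoct-5-enoate F7. The same rearrangement (ZnCl2, dioxane/H2O) gives methyl (5Z,7S)-7-[(1R,5S)-4-bromo-5-hydroxy-2-oxocyclopent-3-en-1-yl]-7-[(tert-butyldimethylsilyl)oxy]hept-5-enoate F8. Addition of 15 gives methyl (5Z,7S)-7-[(1R,2S,5S)-4-bromo-2,5-dihydroxy-2-(oct-2-yn-1-yl)cyclopent-3-en-1-yl]-7-[(tert-butyldimethylsilyl)oxy]hept-5-enoate F9. Lindlar reduction gives methyl (5Z,7S)-7-{(1R,2S,5S)-4-bromo-2,5-dihydroxy-2-[(2Z)-oct-2-en-1-yl]cyclopent-3-en-1-yl}-7-[(tert-butyldimethylsilyl)oxy]hept-5-enoate F10, and MnO2 (CH2Cl2) oxidises its 2‑bromoallylic alcohol to 21. This drops steps 9–11; its own risk is hydrolysis of the vinylogous acyl bromide F8 during the aqueous rearrangement.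

**Further compounds**

F1 | step 6 | methyl (5Z,7R)-7-[(tert-butyldimethylsilyl)oxy]-8-(furan-2-yl)oct-5-enoate | COC(=O)CCC/C=C\[C@H](O[Si](C)(C)C(C)(C)C)Cc1ccco1
F2 | step 6 | methyl (5Z,7R)-7-[(tert-butyldimethylsilyl)oxy]-8-(2,3,7-trioxabicyclo[2.2.1]hept-5-en-1-yl)oct-5-enoate | COC(=O)CCC/C=C\[C@H](O[Si](C)(C)C(C)(C)C)CC12OOC(C=C1)O2
F3 | step 6 | methyl (5Z,7R,10Z)-7-[(tert-butyldimethylsilyl)oxy]-9,12-dioxododeca-5,10-dienoate | COC(=O)CCC/C=C\[C@H](O[Si](C)(C)C(C)(C)C)CC(=O)/C=C\C=O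
F4 | step 7 | allylzinc bromide | C=CC[Zn]Br
F5 | step 7 | methyl (5Z,7S)-7-[(tert-butyldimethylsilyl)oxy]-7-[(1R,2R,5R)-2,5-dihydroxy-2-(prop-2-en-1-yl)cyclopent-3-en-1-yl]hept-5-enoate | COC(=O)CCC/C=C\[C@H](O[Si](C)(C)C(C)(C)C)[C@@H]1[C@@](O)(CC=C)C=C[C@H]1O
F6 | step 11 | 4-bromo-2-furyllithium | [Li]c1cc(Br)co1
F7 | step 11 | methyl (5Z,7S)-8-(4-bromofuran-2-yl)-7-[(tert-butyldimethylsilyl)oxy]-8-hydroxyoct-5-enoate (C8 epimers) | COC(=O)CCC/C=C\[C@H](O[Si](C)(C)C(C)(C)C)C(O)c1cc(Br)co1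
F8 | step 11 | methyl (5Z,7S)-7-[(1R,5S)-4-bromo-5-hydroxy-2-oxocyclopent-3-en-1-yl]-7-[(tert-butyldimethylsilyl)oxy]hept-5-enoate | COC(=O)CCC/C=C\[C@H](O[Si](C)(C)C(C)(C)C)[C@@H]1C(=O)C=C(Br)[C@H]1O
F9 | step 11 | methyl (5Z,7S)-7-[(1R,2S,5S)-4-bromo-2,5-dihydroxy-2-(oct-2-yn-1-yl)cyclopent-3-en-1-yl]-7-[(tert-butyldimethylsilyl)oxy]hept-5-enoate | COC(=O)CCC/C=C\[C@H](O[Si](C)(C)C(C)(C)C)[C@@H]1[C@@](O)(CC#CCCCCC)C=C(Br)[C@H]1O
F10 | step 11 | methyl (5Z,7S)-7-{(1R,2S,5S)-4-bromo-2,5-dihydroxy-2-[(2Z)-oct-2-en-1-yl]cyclopent-3-en-1-yl}-7-[(tert-butyldimethylsilyl)oxy]hept-5-enoate | COC(=O)CCC/C=C\[C@H](O[Si](C)(C)C(C)(C)C)[C@@H]1[C@@](O)(C/C=C\CCCCC)C=C(Br)[C@H]1O
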